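**Plan**

- Eremophilane numbering is used (ring A = C1–C5, C10; ring B = C5–C10; C11 = isopropylidene carbon; C4' = side-chain carbinol). Retrosynthetic cuts, in order: the C3–O ester bond and both (Z)-alkenes (from alkynes); C7=C11 (aldol with acetone); the C8 ketone/C9–OH pair back to a C9 ketone (1,2-carbonyl shift); then C2–C3 and C4–C5 of ring A together.
- Enabling feature: in ring A the trans O–C3–C4–Me unit lies between the CH2 carbon C2 and the quaternary C5, and C9, next to the fusion carbon C10, is oxygenated. With C9 as a ketone and a C1=C10 alkene, ring A is the formal inverse-demand [4+2] adduct of the 2-vinyl enone C2=C1–C10(=C5)–C9=O and an (E)-propenyl silyl ether. The C9 carbonyl is the activating group; it is later moved to C8 while C9 keeps its oxygen.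
- Forward order: ring B is bought (3-methylcyclohex-2-enone) and vinylated at C10; ring A is annulated in step 5; then C10–H, the C9→C8 carbonyl shift, the isopropylidene group, and last the side chain.
- Stereochemistry: C3, C4 and C5 arise in the key step under catalyst control (C4 and C3 follow C5 through enol ether geometry and chair closure). C10 comes from axial protonation anti to the C5 methyl, C9 from equilibration to the equatorial position, C4' from purchased (S)-pent-1-yn-3-ol, and both (Z)-alkenes from semihydrogenation.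

Key step: step 5

Assumption: (S)-pent-1-yn-3-ol (21) is taken as a purchasable building block, and the descriptor (S,S) of the IDPi acid in step 5 stands for the catalyst enantiomer that exposes the Si face of C5 of enone 3.

**Route**

Step 1
Reactants: 1 3-methylcyclohex-2-en-1-one
Product: 2 2-iodo-3-methylcyclohex-2-en-1-one
Conditions: I2, K2CO3, DMAP (cat.), THF/H2O, rt
Reagents that add atoms: iodine, II
Why: Nucleophile-catalysed α-iodination of an enone (conjugate addition of DMAP, iodination of the enolate, elimination) is established for β-alkyl cyclohexenones and forms no stereocenter.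

Step 2
Reactants: 2 2-iodo-3-methylcyclohex-2-en-1-one
Product: 3 2-ethenyl-3-methylcyclohex-2-en-1-one
Conditions: CH2=CHSnBu3, Pd2(dba)3 (cat.), AsPh3, CuI, NMP, rt to 50 °C
Reagents that add atoms: tributyl(vinyl)stannane, C=C[Sn](CCCC)(CCCC)CCCC
Why: Stille coupling of α-iodo enones with vinylstannanes under arsine/copper co-catalysis is a standard route to 2-vinyl enones.

Step 3
Reactants: 4 prop-2-en-1-ol
Product: 5 triethyl(prop-2-en-1-yloxy)silane
Conditions: Et3SiCl, imidazole, CH2Cl2, 0 °C to rt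
Reagents that add atoms: chlorotriethylsilane, CC[Si](Cl)(CC)CC
Why: Routine silylation of a primary alcohol.

Step 4
Reactants: 5 triethyl(prop-2-en-1-yloxy)silane
Product: 6 triethyl[(1E)-prop-1-en-1-yloxy]silane
Conditions: [Ir(cod)(PMePh2)2]PF6 (1 mol %, pre-activated with H2, then degassed), THF, rt
Reagents that add atoms: none
Why: Cationic-iridium-catalysed isomerisation of allyl silyl ethers (1,3-hydrogen shift through a π-allyl hydride) is known to give (E)-silyl enol ethers under kinetic control.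

Step 5
Reactants: 3 2-ethenyl-3-methylcyclohex-2-en-1-one (1.2 equiv); 6 triethyl[(1E)-prop-1-en-1-yloxy]silane
Product: 7 (4aR,5R,6R)-4a,5-dimethyl-6-(triethylsilyloxy)-3,4,4a,5,6,7-hexahydronaphthalen-1(2H)-one
Conditions: (S,S)-IDPi (BINOL-derived N-triflyl imidodiphosphorimidate Brønsted acid, 5 mol %), toluene, −60 °C
Reagents that add atoms: none
Why: Proposed new method: the acid silylates itself from 6 and the resulting silylium–IDPi ion pair activates the C9 carbonyl of 3, so that C4 of 6 bonds to the β-carbon C5 (Mukaiyama–Michael mode, in which the first bond forms before the diene must become s-cis, so the Z-methyl on C5 that blocks concerted cycloadditions of this diene is no obstacle) and the silyloxocarbenium carbon C3 is then taken by C2, the γ-terminus of the silyl dienol ether, which releases the silylium ion for the next turnover. The closest known reaction types are silylium-catalysed Mukaiyama–Michael additions and vinylogous Mukaiyama aldol reactions under IDPi control, and Lewis-acid-promoted inverse-electron-demand [4+2] reactions of vinyl ethers with 2-acyl dienes. Ring A closes in a 6-(enolendo)-exo-trig vinylogous aldol mode; closure through C10 would give a cyclobutane and closure through oxygen a 2-silyloxydihydropyran, both of which should reopen under the conditions, so the cyclohexene is the expected sink. C5 is set by the chiral anion (attack on the Si face of C5 is required), C4 by the (E)-geometry of 6 in a compact arrangement with the silyloxy group over the developing dienolate (C4–Me ends cis to C5–Me), and C3 by the chair-like closure that places OSiEt3 and C4–Me equatorial and trans, an axial OSiEt3 being 1,3-diaxial to the C5 methyl. The step needs site selectivity for C5 of 3 over C1 of the product enone, which the excess of 3 and the low temperature are meant to secure, and regioselectivity, which is built in because C5 is the only acceptor carbon conjugated to the carbonyl and C2 the only dienolate terminus that can reach C3 in a six-membered ring.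

Step 6
Reactants: 7 (4aR,5R,6R)-4a,5-dimethyl-6-(triethylsilyloxy)-3,4,4a,5,6,7-hexahydronaphthalen-1(2H)-one
Product: 9 (4aR,5R,6R,8aR)-4a,5-dimethyl-6-(triethylsilyloxy)octahydronaphthalen-1(2H)-one, via lithium enolate 8 (not isolated)
Conditions: Li, NH3(l), THF, t-BuOH (1 equiv), −78 °C; then NH4Cl
Reagents that add atoms: none
Why: Dissolving-metal (Birch-type) conjugate reduction gives the C9/C10 enolate, which should be protonated at C10 axially on the α-face, anti to the axial C5 methyl, to give the trans ring fusion (C10 is α to the ketone, so the trans isomer is also open to equilibration).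

Step 7
Reactants: 9 (4aR,5R,6R,8aR)-4a,5-dimethyl-6-(triethylsilyloxy)octahydronaphthalen-1(2H)-one
Product: 11 tert-butyl{[(4aR,5R,6R,8aR)-4a,5-dimethyl-6-(triethylsilyloxy)-3,4,4a,5,6,7,8,8a-octahydronaphthalen-1-yl]oxy}dimethylsilane, via lithium enolate 10 (not isolated)
Conditions: LiN(iPr)2, THF, −78 °C; then TBSOTf, −78 to 0 °C
Reagents that add atoms: tert-butyldimethylsilyl trifluoromethanesulfonate, CC(C)(C)[Si](C)(C)OS(=O)(=O)C(F)(F)F
Why: Kinetic deprotonation takes the C8 methylene and not the hindered C10 methine, and O-silylation fixes the C8=C9 enol ether.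

Step 8
Reactants: 11 tert-butyl{[(4aR,5R,6R,8aR)-4a,5-dimethyl-6-(triethylsilyloxy)-3,4,4a,5,6,7,8,8a-octahydronaphthalen-1-yl]oxy}dimethylsilane
Product: 13 (1R,2R,4aR,5R,6R,8aR)-1-[tert-butyl(dimethyl)silyloxy]-4a,5-dimethyl-6-(triethylsilyloxy)decahydronaphthalen-2-ol, via alkylborane 12 (not isolated)
Conditions: BH3·THF, THF, 0 °C; then NaOH, H2O2, 0 °C
Reagents that add atoms: hydrogen peroxide, OO
Why: Hydroboration–oxidation of a silyl enol ether places boron on the β-carbon C8 and gives the trans β-silyloxy alcohol by syn addition, expected from the α-face opposite the axial C5 methyl; the other trans isomer would converge to the same ketone in step 9.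

Step 9
Reactants: 13 (1R,2R,4aR,5R,6R,8aR)-1-[tert-butyl(dimethyl)silyloxy]-4a,5-dimethyl-6-(triethylsilyloxy)decahydronaphthalen-2-ol
Product: 15 (1S,4aR,5R,6R,8aR)-1-[tert-butyl(dimethyl)silyloxy]-4a,5-dimethyl-6-(triethylsilyloxy)octahydronaphthalen-2(1H)-one, via axial silyloxy ketone 14 (not isolated)
Conditions: DMP, pyridine, CH2Cl2, rt; then DBU, CH2Cl2, rt to 40 °C
Reagents that add atoms: none
Why: Periodinane oxidation gives the C8 ketone, and base epimerisation through the C8/C9 enol moves the 9β-silyloxy group (1,3-diaxial to the C5 methyl) to the equatorial 9α-position under thermodynamic control, completing the 1,2-carbonyl transposition.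

Step 10
Reactants: 15 (1S,4aR,5R,6R,8aR)-1-[tert-butyl(dimethyl)silyloxy]-4a,5-dimethyl-6-(triethylsilyloxy)octahydronaphthalen-2(1H)-one
Product: 17 (1S,3S,4aR,5R,6R,8aR)-1-[tert-butyl(dimethyl)silyloxy]-3-(2-hydroxypropan-2-yl)-4a,5-dimethyl-6-(triethylsilyloxy)octahydronaphthalen-2(1H)-one, via lithium enolate 16 (not isolated)
Conditions: LiN(iPr)2, THF, −78 °C; then acetone, −78 °C; aq. NH4Cl
Reagents that add atoms: acetone, CC(C)=O
Why: Kinetic enolisation occurs at the C7 methylene (the C9 methine is hindered and oxygen-substituted) and aldol addition to acetone follows; the C7 stereocenter (drawn equatorial) is removed in step 11.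

Step 11
Reactants: 17 (1S,3S,4aR,5R,6R,8aR)-1-[tert-butyl(dimethyl)silyloxy]-3-(2-hydroxypropan-2-yl)-4a,5-dimethyl-6-(triethylsilyloxy)octahydronaphthalen-2(1H)-one
Product: 19 (1S,4aR,5R,6R,8aR)-1-[tert-butyl(dimethyl)silyloxy]-4a,5-dimethyl-3-(propan-2-ylidene)-6-(triethylsilyloxy)octahydronaphthalen-2(1H)-one, via mesylate 18 (not isolated)
Conditions: MsCl, Et3N, CH2Cl2, 0 °C; then DBU, rt
Reagents that add atoms: none
Why: Mesylation of the tertiary aldol and E1cB elimination through the C7 enolate give the conjugated, tetrasubstituted isopropylidene enone.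

Step 12
Reactants: 19 (1S,4aR,5R,6R,8aR)-1-[tert-butyl(dimethyl)silyloxy]-4a,5-dimethyl-3-(propan-2-ylidene)-6-(triethylsilyloxy)octahydronaphthalen-2(1H)-one
Product: 20 (1S,4aR,5R,6R,8aR)-1-[tert-butyl(dimethyl)silyloxy]-6-hydroxy-4a,5-dimethyl-3-(propan-2-ylidene)octahydronaphthalen-2(1H)-one
Conditions: PPTS, MeOH/CH2Cl2, 0 °C
Reagents that add atoms: none
Why: Acid-catalysed methanolysis removes a secondary triethylsilyl ether selectively in the presence of the more robust tert-butyldimethylsilyl ether.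

Step 13
Reactants: 21 (3S)-pent-1-yn-3-ol; 22 hex-2-ynoic acid
Product: 23 (3S)-pent-1-yn-3-yl hex-2-ynoate
Conditions: DCC, DMAP (cat.), CH2Cl2, 0 °C
Reagents that add atoms: none
Why: Steglich esterification forms the acyl–oxygen bond and leaves the carbinol stereocenter untouched.

Step 14
Reactants: 23 (3S)-pent-1-yn-3-yl hex-2-ynoate
Product: 25 (4S)-4-(hex-2-ynoyloxy)hex-2-ynoic acid, via lithium acetylide 24 (not isolated)
Conditions: LiN(SiMe3)2, THF, −78 °C; CO2; then aq. HCl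
Reagents that add atoms: carbon dioxide, O=C=O
Why: The terminal alkyne is deprotonated by the hindered amide at low temperature without attack on the ester, and the acetylide is carboxylated.

Step 15
Reactants: 20 (1S,4aR,5R,6R,8aR)-1-[tert-butyl(dimethyl)silyloxy]-6-hydroxy-4a,5-dimethyl-3-(propan-2-ylidene)octahydronaphthalen-2(1H)-one; 25 (4S)-4-(hex-2-ynoyloxy)hex-2-ynoic acid
Product: 26 (1S,4aR,5R,6R,8aR)-1-[tert-butyl(dimethyl)silyloxy]-4a,5-dimethyl-2-oxo-3-(propan-2-ylidene)decahydronaphthalen-6-yl (4S)-4-(hex-2-ynoyloxy)hex-2-ynoate (ring locants as in 20)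
Conditions: DCC, DMAP (cat.), CH2Cl2, −20 to 0 °C
Reagents that add atoms: none
Why: Steglich esterification of the equatorial C3 alcohol, with the alkynoic acid used in place of the (Z)-enoic acid so that acyl activation cannot cause Z/E isomerisation.

Step 16
Reactants: 26 (1S,4aR,5R,6R,8aR)-1-[tert-butyl(dimethyl)silyloxy]-4a,5-dimethyl-2-oxo-3-(propan-2-ylidene)decahydronaphthalen-6-yl (4S)-4-(hex-2-ynoyloxy)hex-2-ynoate
Product: 27 (1S,4aR,5R,6R,8aR)-1-[tert-butyl(dimethyl)silyloxy]-4a,5-dimethyl-2-oxo-3-(propan-2-ylidene)decahydronaphthalen-6-yl (2Z,4S)-4-[(2Z)-hex-2-enoyloxy]hex-2-enoate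
Conditions: H2 (1 atm), Pd/CaCO3 poisoned with Pb(OAc)2, quinoline, EtOAc, rt
Reagents that add atoms: none
Why: Poisoned-palladium semihydrogenation adds hydrogen syn to both ynoates and sets the two (Z)-alkenes, while the tetrasubstituted enone should be inert.

Step 17
Reactants: 27 (1S,4aR,5R,6R,8aR)-1-[tert-butyl(dimethyl)silyloxy]-4a,5-dimethyl-2-oxo-3-(propan-2-ylidene)decahydronaphthalen-6-yl (2Z,4S)-4-[(2Z)-hex-2-enoyloxy]hex-2-enoate
Product: 28 CNP0170141.1, (1S,4aR,5R,6R,8aR)-1-hydroxy-4a,5-dimethyl-2-oxo-3-(propan-2-ylidene)decahydronaphthalen-6-yl (2Z,4S)-4-[(2Z)-hex-2-enoyloxy]hex-2-enoate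
Conditions: HF·pyridine, pyridine, THF, 0 °C to rt
Reagents that add atoms: none
Why: Fluoride cleavage of the silyl ether under non-basic conditions should leave the γ-acyloxy (Z)-enoate and the α-ketol untouched.

**Compound list**

1 | 3-methylcyclohex-2-en-1-one | CC1=CC(=O)CCC1 | starting material
2 | 2-iodo-3-methylcyclohex-2-en-1-one | CC1=C(I)C(=O)CCC1 | intermediate
3 | 2-ethenyl-3-methylcyclohex-2-en-1-one | C=CC1=C(C)CCCC1=O | intermediate
4 | prop-2-en-1-ol (allyl alcohol) | C=CCO | starting material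
5 | triethyl(prop-2-en-1-yloxy)silane | C=CCO[Si](CC)(CC)CC | intermediate
6 | triethyl[(1E)-prop-1-en-1-yloxy]silane | C/C=C/O[Si](CC)(CC)CC | intermediate
7 | (4aR,5R,6R)-4a,5-dimethyl-6-(triethylsilyloxy)-3,4,4a,5,6,7-hexahydronaphthalen-1(2H)-one | CC[Si](CC)(CC)O[C@@H]1CC=C2C(=O)CCC[C@]2(C)[C@H]1C | intermediate
8 | lithium (4aR,5R,6R)-4a,5-dimethyl-6-(triethylsilyloxy)-2,3,4,4a,5,6,7,8-octahydronaphthalen-1-olate (C9/C10 enolate) | CC[Si](CC)(CC)O[C@@H]1CCC2=C(O[Li])CCC[C@]2(C)[C@H]1C | intermediate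
9 | (4aR,5R,6R,8aR)-4a,5-dimethyl-6-(triethylsilyloxy)octahydronaphthalen-1(2H)-one (trans-fused) | CC[Si](CC)(CC)O[C@@H]1CC[C@H]2C(=O)CCC[C@]2(C)[C@H]1C | intermediate
10 | lithium (4aR,5R,6R,8aR)-4a,5-dimethyl-6-(triethylsilyloxy)-3,4,4a,5,6,7,8,8a-octahydronaphthalen-1-olate (C8/C9 enolate) | CC[Si](CC)(CC)O[C@@H]1CC[C@H]2C(O[Li])=CCC[C@]2(C)[C@H]1C | intermediate
11 | tert-butyl{[(4aR,5R,6R,8aR)-4a,5-dimethyl-6-(triethylsilyloxy)-3,4,4a,5,6,7,8,8a-octahydronaphthalen-1-yl]oxy}dimethylsilane | CC[Si](CC)(CC)O[C@@H]1CC[C@H]2C(O[Si](C)(C)C(C)(C)C)=CCC[C@]2(C)[C@H]1C | intermediate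
12 | [(1S,2R,4aR,5R,6R,8aR)-1-[tert-butyl(dimethyl)silyloxy]-4a,5-dimethyl-6-(triethylsilyloxy)decahydronaphthalen-2-yl]borane (8α-boryl, 9β-silyloxy) | CC[Si](CC)(CC)O[C@@H]1CC[C@H]2[C@@H](O[Si](C)(C)C(C)(C)C)[C@H](B)CC[C@]2(C)[C@H]1C | intermediate
13 | (1R,2R,4aR,5R,6R,8aR)-1-[tert-butyl(dimethyl)silyloxy]-4a,5-dimethyl-6-(triethylsilyloxy)decahydronaphthalen-2-ol (8α-OH, 9β-OTBS) | CC[Si](CC)(CC)O[C@@H]1CC[C@H]2[C@@H](O[Si](C)(C)C(C)(C)C)[C@H](O)CC[C@]2(C)[C@H]1C | intermediate
14 | (1R,4aR,5R,6R,8aR)-1-[tert-butyl(dimethyl)silyloxy]-4a,5-dimethyl-6-(triethylsilyloxy)octahydronaphthalen-2(1H)-one (9β-OTBS, axial) | CC[Si](CC)(CC)O[C@@H]1CC[C@H]2[C@@H](O[Si](C)(C)C(C)(C)C)C(=O)CC[C@]2(C)[C@H]1C | intermediate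
15 | (1S,4aR,5R,6R,8aR)-1-[tert-butyl(dimethyl)silyloxy]-4a,5-dimethyl-6-(triethylsilyloxy)octahydronaphthalen-2(1H)-one (9α-OTBS, equatorial) | CC[Si](CC)(CC)O[C@@H]1CC[C@H]2[C@H](O[Si](C)(C)C(C)(C)C)C(=O)CC[C@]2(C)[C@H]1C | intermediate
16 | lithium (1S,4aR,5R,6R,8aR)-1-[tert-butyl(dimethyl)silyloxy]-4a,5-dimethyl-6-(triethylsilyloxy)-1,4,4a,5,6,7,8,8a-octahydronaphthalen-2-olate (C7/C8 enolate) | CC[Si](CC)(CC)O[C@@H]1CC[C@H]2[C@H](O[Si](C)(C)C(C)(C)C)C(O[Li])=CC[C@]2(C)[C@H]1C | intermediate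
17 | (1S,3S,4aR,5R,6R,8aR)-1-[tert-butyl(dimethyl)silyloxy]-3-(2-hydroxypropan-2-yl)-4a,5-dimethyl-6-(triethylsilyloxy)octahydronaphthalen-2(1H)-one | CC[Si](CC)(CC)O[C@@H]1CC[C@H]2[C@H](O[Si](C)(C)C(C)(C)C)C(=O)[C@H](C(C)(C)O)C[C@]2(C)[C@H]1C | intermediate
18 | 2-[(1S,3S,4aR,5R,6R,8aR)-1-[tert-butyl(dimethyl)silyloxy]-4a,5-dimethyl-2-oxo-6-(triethylsilyloxy)decahydronaphthalen-3-yl]propan-2-yl methanesulfonate | CC[Si](CC)(CC)O[C@@H]1CC[C@H]2[C@H](O[Si](C)(C)C(C)(C)C)C(=O)[C@H](C(C)(C)OS(C)(=O)=O)C[C@]2(C)[C@H]1C | intermediate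
19 | (1S,4aR,5R,6R,8aR)-1-[tert-butyl(dimethyl)silyloxy]-4a,5-dimethyl-3-(propan-2-ylidene)-6-(triethylsilyloxy)octahydronaphthalen-2(1H)-one | CC[Si](CC)(CC)O[C@@H]1CC[C@H]2[C@H](O[Si](C)(C)C(C)(C)C)C(=O)C(=C(C)C)C[C@]2(C)[C@H]1C | intermediate
20 | (1S,4aR,5R,6R,8aR)-1-[tert-butyl(dimethyl)silyloxy]-6-hydroxy-4a,5-dimethyl-3-(propan-2-ylidene)octahydronaphthalen-2(1H)-one | O[C@@H]1CC[C@H]2[C@H](O[Si](C)(C)C(C)(C)C)C(=O)C(=C(C)C)C[C@]2(C)[C@H]1C | intermediate
21 | (3S)-pent-1-yn-3-ol | O[C@H](C#C)CC | starting material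
22 | hex-2-ynoic acid | CCCC#CC(=O)O | starting material
23 | (3S)-pent-1-yn-3-yl hex-2-ynoate | CCCC#CC(=O)O[C@H](C#C)CC | intermediate
24 | lithium (3S)-3-(hex-2-ynoyloxy)pent-1-yn-1-ide | CCCC#CC(=O)O[C@H](C#C[Li])CC | intermediate
25 | (4S)-4-(hex-2-ynoyloxy)hex-2-ynoic acid | CCCC#CC(=O)O[C@H](C#CC(=O)O)CC | intermediate
26 | (1S,4aR,5R,6R,8aR)-1-[tert-butyl(dimethyl)silyloxy]-4a,5-dimethyl-2-oxo-3-(propan-2-ylidene)decahydronaphthalen-6-yl (4S)-4-(hex-2-ynoyloxy)hex-2-ynoate | CCCC#CC(=O)O[C@H](C#CC(=O)O[C@@H]1CC[C@H]2[C@H](O[Si](C)(C)C(C)(C)C)C(=O)C(=C(C)C)C[C@]2(C)[C@H]1C)CC | intermediate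
27 | (1S,4aR,5R,6R,8aR)-1-[tert-butyl(dimethyl)silyloxy]-4a,5-dimethyl-2-oxo-3-(propan-2-ylidene)decahydronaphthalen-6-yl (2Z,4S)-4-[(2Z)-hex-2-enoyloxy]hex-2-enoate | CCC/C=C\C(=O)O[C@H](/C=C\C(=O)O[C@@H]1CC[C@H]2[C@H](O[Si](C)(C)C(C)(C)C)C(=O)C(=C(C)C)C[C@]2(C)[C@H]1C)CC | intermediate
28 | CNP0170141.1, (1S,4aR,5R,6R,8aR)-1-hydroxy-4a,5-dimethyl-2-oxo-3-(propan-2-ylidene)decahydronaphthalen-6-yl (2Z,4S)-4-[(2Z)-hex-2-enoyloxy]hex-2-enoate | CCC/C=C\C(=O)O[C@H](/C=C\C(=O)O[C@@H]1CC[C@H]2[C@H](O)C(=O)C(=C(C)C)C[C@]2(C)[C@H]1C)CC | target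

**Step count and risks**

Total step count: 17. Longest linear sequence: 13 steps (1, 2, 5–12, 15–17).

Steps most likely to fail:

Step 5 (Proposed new method). The enol ether may add too slowly to the β,β-disubstituted acceptor carbon, and the intermediate may close through oxygen or take up a second enol ether at C1 of the product. The chiral anion may also give low or reversed facial discrimination (the antipodal acid would answer a reversed sense only). Fallback, from 2 back to 9, a stepwise Claisen relay using known reaction types: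
- Corey–Bakshi–Shibata reduction of 2 [(S)-2-methyl-CBS-oxazaborolidine, BH3·SMe2] should give (1R)-2-iodo-3-methylcyclohex-2-en-1-ol F1. Acylation (propanoyl chloride, pyridine) gives (1R)-2-iodo-3-methylcyclohex-2-en-1-yl propanoate F2.
- Ireland–Claisen rearrangement [LiN(iPr)2, Me3SiCl, THF, −78 °C to rt] forms C4–C5 with suprafacial transfer of the carbinol configuration to the quaternary carbon, giving (2R)-2-[(1R)-2-iodo-1-methylcyclohex-2-en-1-yl]propanoic acid F3.
- The acid is converted (carbonyldiimidazole, MeNHOMe·HCl) into (2R)-2-[(1R)-2-iodo-1-methylcyclohex-2-en-1-yl]-N-methoxy-N-methylpropanamide F4, and CH2=CHMgBr then gives (4R)-4-[(1R)-2-iodo-1-methylcyclohex-2-en-1-yl]pent-1-en-3-one F5.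
- The C10 vinyl radical from F5 (Bu3SnH, AIBN, benzene, 80 °C) closes ring A by 6-endo addition to the enone terminus, giving (1R,8aR)-1,8a-dimethyl-3,4,6,7,8,8a-hexahydronaphthalen-2(1H)-one F6. C4 is α to the ketone here and can be equilibrated (NaOMe, MeOH) to the equatorial methyl should the rearrangement deliver the epimer.
- Dissolving-metal reduction (Li, NH3, EtOH; thermodynamic, equatorial alcohol) gives (1R,2R,8aR)-1,8a-dimethyl-1,2,3,4,6,7,8,8a-octahydronaphthalen-2-ol F7, and silylation (Et3SiCl, imidazole) gives triethyl{[(1R,2R,8aR)-1,8a-dimethyl-1,2,3,4,6,7,8,8a-octahydronaphthalen-2-yl]oxy}silane F8.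
- Hydroboration–oxidation (BH3·THF; NaOH, H2O2) from the face opposite the angular methyl gives the trans-fused (1R,4aR,5R,6R,8aR)-4a,5-dimethyl-6-(triethylsilyloxy)decahydronaphthalen-1-ol F9, which periodinane oxidation (DMP) converts into 9.

Step 8. The trans β-silyloxy organoborane may undergo β-elimination (loss of the C9 oxygen and formation of the C8=C9 alkene), or the silyl group may migrate during the basic peroxide work-up. Fallback, from 9 back to 13, an enolate oxidation followed by oxidation-level exchange: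
- The kinetic enolate of 9 [KN(SiMe3)2, THF, −78 °C] is hydroxylated with 2-(benzenesulfonyl)-3-phenyloxaziridine on the α-face to give (2R,4aR,5R,6R,8aR)-2-hydroxy-4a,5-dimethyl-6-(triethylsilyloxy)octahydronaphthalen-1(2H)-one F10.
- Acetylation (Ac2O, pyridine, DMAP) gives (2R,4aR,5R,6R,8aR)-4a,5-dimethyl-1-oxo-6-(triethylsilyloxy)decahydronaphthalen-2-yl acetate F11.
- NaBH4 reduction (MeOH, −20 °C), with hydride delivered from the α-face away from the C5 methyl, gives (1R,2R,4aR,5R,6R,8aR)-1-hydroxy-4a,5-dimethyl-6-(triethylsilyloxy)decahydronaphthalen-2-yl acetate F12.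
- Silylation (TBSOTf, 2,6-lutidine) gives (1R,2R,4aR,5R,6R,8aR)-1-[tert-butyl(dimethyl)silyloxy]-4a,5-dimethyl-6-(triethylsilyloxy)decahydronaphthalen-2-yl acetate F13, and methanolysis of the acetate (K2CO3, MeOH) returns 13.

Step 6. Enolate 8 may be protonated from the β-face (cis ring fusion), or the ketone may be over-reduced. Fallback, from 7 back to 9, a hydroxyl-directed hydrogenation in place of enolate protonation:
- The triethylsilyl ether of 7 is removed (PPTS, MeOH) to give (4aR,5R,6R)-6-hydroxy-4a,5-dimethyl-3,4,4a,5,6,7-hexahydronaphthalen-1(2H)-one F14.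
- The homoallylic 3α-hydroxyl then directs [Ir(cod)(PCy3)(py)]PF6/H2 (CH2Cl2, rt) to the α-face of C1=C10 to give the trans-fused (4aR,5R,6R,8aR)-6-hydroxy-4a,5-dimethyloctahydronaphthalen-1(2H)-one F15.
- Resilylation (Et3SiCl, imidazole) returns 9.

Further compounds
F1 | step 5 | (1R)-2-iodo-3-methylcyclohex-2-en-1-ol | O[C@@H]1CCCC(C)=C1I
F2 | step 5 | (1R)-2-iodo-3-methylcyclohex-2-en-1-yl propanoate | CCC(=O)O[C@@H]1CCCC(C)=C1I
F3 | step 5 | (2R)-2-[(1R)-2-iodo-1-methylcyclohex-2-en-1-yl]propanoic acid | OC(=O)[C@H](C)[C@@]1(C)CCCC=C1I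
F4 | step 5 | (2R)-2-[(1R)-2-iodo-1-methylcyclohex-2-en-1-yl]-N-methoxy-N-methylpropanamide | CON(C)C(=O)[C@H](C)[C@@]1(C)CCCC=C1I
F5 | step 5 | (4R)-4-[(1R)-2-iodo-1-methylcyclohex-2-en-1-yl]pent-1-en-3-one | C=CC(=O)[C@H](C)[C@@]1(C)CCCC=C1I
F6 | step 5 | (1R,8aR)-1,8a-dimethyl-3,4,6,7,8,8a-hexahydronaphthalen-2(1H)-one | O=C1CCC2=CCCC[C@]2(C)[C@H]1C
F7 | step 5 | (1R,2R,8aR)-1,8a-dimethyl-1,2,3,4,6,7,8,8a-octahydronaphthalen-2-ol | O[C@@H]1CCC2=CCCC[C@]2(C)[C@H]1C
F8 | step 5 | triethyl{[(1R,2R,8aR)-1,8a-dimethyl-1,2,3,4,6,7,8,8a-octahydronaphthalen-2-yl]oxy}silane | CC[Si](CC)(CC)O[C@@H]1CCC2=CCCC[C@]2(C)[C@H]1C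
F9 | step 5 | (1R,4aR,5R,6R,8aR)-4a,5-dimethyl-6-(triethylsilyloxy)decahydronaphthalen-1-ol | CC[Si](CC)(CC)O[C@@H]1CC[C@H]2[C@H](O)CCC[C@]2(C)[C@H]1C
F10 | step 8 | (2R,4aR,5R,6R,8aR)-2-hydroxy-4a,5-dimethyl-6-(triethylsilyloxy)octahydronaphthalen-1(2H)-one | CC[Si](CC)(CC)O[C@@H]1CC[C@H]2C(=O)[C@H](O)CC[C@]2(C)[C@H]1C
F11 | step 8 | (2R,4aR,5R,6R,8aR)-4a,5-dimethyl-1-oxo-6-(triethylsilyloxy)decahydronaphthalen-2-yl acetate | CC[Si](CC)(CC)O[C@@H]1CC[C@H]2C(=O)[C@H](OC(C)=O)CC[C@]2(C)[C@H]1C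
F12 | step 8 | (1R,2R,4aR,5R,6R,8aR)-1-hydroxy-4a,5-dimethyl-6-(triethylsilyloxy)decahydronaphthalen-2-yl acetate | CC[Si](CC)(CC)O[C@@H]1CC[C@H]2[C@@H](O)[C@H](OC(C)=O)CC[C@]2(C)[C@H]1C
F13 | step 8 | (1R,2R,4aR,5R,6R,8aR)-1-[tert-butyl(dimethyl)silyloxy]-4a,5-dimethyl-6-(triethylsilyloxy)decahydronaphthalen-2-yl acetate | CC[Si](CC)(CC)O[C@@H]1CC[C@H]2[C@@H](O[Si](C)(C)C(C)(C)C)[C@H](OC(C)=O)CC[C@]2(C)[C@H]1C
F14 | step 6 | (4aR,5R,6R)-6-hydroxy-4a,5-dimethyl-3,4,4a,5,6,7-hexahydronaphthalen-1(2H)-one | O[C@@H]1CC=C2C(=O)CCC[C@]2(C)[C@H]1C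
F15 | step 6 | (4aR,5R,6R,8aR)-6-hydroxy-4a,5-dimethyloctahydronaphthalen-1(2H)-one | O[C@@H]1CC[C@H]2C(=O)CCC[C@]2(C)[C@H]1C
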